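**Retrosynthetic overview**
- The C2=C3 bond and the free 4-OH come last, by E1cB opening of a 3,4-O-isopropylidene ketol with loss of acetone.
- The only ring is closed in that same final operation by an interrupted polyketide-type aldol: the methyl-ketone carbon (C6) adds to the oleoyl-derived ketone (C5) of an acyclic 1,5-diketone. This is the bond the polyketide synthase makes, stopped at the tertiary ketol; C4 steers C5.
- The 1,5-diketone comes from a C3–C4 amine-catalysed syn-aldol between (10Z)-1-hydroxynonadec-10-en-2-one and ketal-masked acetoacetaldehyde; this sets C4.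
- The hydroxy ketone comes from oleoyl chloride by one-carbon homologation; the aldehyde comes from fructone.

Assumption: the presumed biosynthesis is an oleoyl-primed tetraketide (anacardic acid/cardanol family) whose ring closes by aldol attack of chain C-2 on the starter carbonyl, with later arene oxidation giving the diol; the SMILES is read as the (4R,5S) cis-diol with an (8Z)-heptadec-8-enyl chain.

**Step 1**
Reactants: 1 oleoyl chloride [(9Z)-octadec-9-enoyl chloride]; 2 tris(trimethylsilyloxy)ethylene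
Product: 5 (10Z)-1-hydroxynonadec-10-en-2-one, via silyl keto ester 3 (not isolated), via hydroxy keto acid 4 (not isolated)
Conditions: 2 (2.2 equiv), neat, 95 °C, 3 h (TMSCl distils off); then dioxane/0.6 M aq HCl, 85 °C, 30 min
Reagents that add atoms: none
Why: Wissner hydroxymethyl-ketone synthesis: the ketene silyl acetal is C-acylated by the acid chloride, and acid hydrolysis then decarboxylation of the α-silyloxy-β-keto silyl ester leaves the one-carbon-homologated α-hydroxy ketone; the isolated Z-alkene is inert and no stereocentre is formed.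

**Step 2**
Reactants: 6 ethyl 2-(2-methyl-1,3-dioxolan-2-yl)acetate (fructone)
Product: 7 2-(2-methyl-1,3-dioxolan-2-yl)acetaldehyde
Conditions: DIBAL-H (1.05 equiv), CH2Cl2, −78 °C, 1 h; MeOH quench, aq Rochelle salt
Reagents that add atoms: none
Why: DIBAL partial reduction of an ester: the aluminium hemiacetal is stable at −78 °C and collapses to the aldehyde only on work-up, and the ketal is untouched.

**Step 3**
Reactants: 5 (10Z)-1-hydroxynonadec-10-en-2-one; 7 2-(2-methyl-1,3-dioxolan-2-yl)acetaldehyde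
Product: 8 (2S,3R,12Z)-2,3-dihydroxy-1-(2-methyl-1,3-dioxolan-2-yl)henicos-12-en-4-one
Conditions: O-tert-butyl-L-threonine (20 mol%), 7 (3 equiv), NMP, 4 °C, 72 h
Reagents that add atoms: none
Why: Primary-amino-acid (Barbas-type) direct syn-aldol: the catalyst forms the hydrogen-bonded (Z)-enamine on the hydroxylated side of the ketone and its carboxylic acid directs the aldehyde, so the L-catalyst gives the (α-R, β-S) syn-diol, by analogy with the (3R,4S)-diols it gives from hydroxyacetone; this sets C4 (R) of the target, while C3 is a sacrificial centre.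

**Step 4**
Reactants: 8 (2S,3R,12Z)-2,3-dihydroxy-1-(2-methyl-1,3-dioxolan-2-yl)henicos-12-en-4-one
Product: 10 (9Z)-1-[(4R,5S)-2,2-dimethyl-5-(2-oxopropyl)-1,3-dioxolan-4-yl]octadec-9-en-1-one, via acetonide ethylene ketal 9 (not isolated)
Conditions: Me2C(OMe)2 (4 equiv), PPTS (10 mol%), acetone, rt, 3 h; then H2O (5 vol%), 50 °C, 8 h
Reagents that add atoms: 2,2-dimethoxypropane COC(C)(C)OC; water O
Why: Acid-catalysed acetalisation then selective ketal hydrolysis: the syn-diol closes to the trans-acetonide, and the ethylene ketal is then cleaved in wet acetone, where the acetonide is held by mass action; PPTS does not enolise the α-alkoxy ketone, so both stereocentres are kept.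

**Step 5**
Reactants: 10 (9Z)-1-[(4R,5S)-2,2-dimethyl-5-(2-oxopropyl)-1,3-dioxolan-4-yl]octadec-9-en-1-one
Product: 13 (4R,5S)-5-[(8Z)-heptadec-8-en-1-yl]-4,5-dihydroxycyclohex-2-en-1-one (CNP0223277.1), via trans-fused acetonide ketol 11 (not isolated), via hemiketal enone 12 (not isolated)
Conditions: L-proline (30 mol%), DMF, rt, 48 h; then DBU (1.5 equiv), 0 °C to rt, 2 h; pH 7 phosphate work-up
Reagents that add atoms: none
Why: Proposed new method: proline condenses with the unhindered methyl ketone and the terminal enamine carbon (C6) adds 6-(enolendo)-exo-trig to the α-alkoxy-activated oleoyl ketone through a chair in which both dioxolane C–O bonds and the C17 chain are equatorial and the forming bond is anti to C4–O (polar Felkin–Anh), so the new tertiary OH is axial and cis to O-4 (sets C5 as S); DBU then enolises C2, the acetonide oxygen on C3 leaves by E1cB and the resulting hemiketal loses acetone to free 4-OH; the closest known reactions are the Hajos–Parrish/Agami proline cyclisation of 1,5-diketones that stops at the ketol and the base-induced β-elimination of acetonides in quinic-acid-derived 3,4-O-isopropylidene cyclohexanones.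

**Compound list**
1 | oleoyl chloride, (9Z)-octadec-9-enoyl chloride | CCCCCCCC/C=C\CCCCCCCC(=O)Cl | starting material
2 | tris(trimethylsilyloxy)ethylene | C[Si](C)(C)OC=C(O[Si](C)(C)C)O[Si](C)(C)C | starting material
3 | trimethylsilyl (11Z)-3-oxo-2-[(trimethylsilyl)oxy]icos-11-enoate (racemic) | CCCCCCCC/C=C\CCCCCCCC(=O)C(O[Si](C)(C)C)C(=O)O[Si](C)(C)C | intermediate
4 | (11Z)-2-hydroxy-3-oxoicos-11-enoic acid (racemic) | CCCCCCCC/C=C\CCCCCCCC(=O)C(O)C(=O)O | intermediate
5 | (10Z)-1-hydroxynonadec-10-en-2-one | CCCCCCCC/C=C\CCCCCCCC(=O)CO | intermediate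
6 | ethyl 2-(2-methyl-1,3-dioxolan-2-yl)acetate (fructone) | CCOC(=O)CC1(C)OCCO1 | starting material
7 | 2-(2-methyl-1,3-dioxolan-2-yl)acetaldehyde | CC1(CC=O)OCCO1 | intermediate
8 | (2S,3R,12Z)-2,3-dihydroxy-1-(2-methyl-1,3-dioxolan-2-yl)henicos-12-en-4-one (syn-diol) | CCCCCCCC/C=C\CCCCCCCC(=O)[C@H](O)[C@@H](O)CC1(C)OCCO1 | intermediate
9 | (9Z)-1-[(4R,5S)-2,2-dimethyl-5-[(2-methyl-1,3-dioxolan-2-yl)methyl]-1,3-dioxolan-4-yl]octadec-9-en-1-one (trans-acetonide) | CCCCCCCC/C=C\CCCCCCCC(=O)[C@@H]1OC(C)(C)O[C@H]1CC2(C)OCCO2 | intermediate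
10 | (9Z)-1-[(4R,5S)-2,2-dimethyl-5-(2-oxopropyl)-1,3-dioxolan-4-yl]octadec-9-en-1-one (trans-acetonide) | CCCCCCCC/C=C\CCCCCCCC(=O)[C@@H]1OC(C)(C)O[C@H]1CC(C)=O | intermediate
11 | (3S,4R,5S)-5-[(8Z)-heptadec-8-en-1-yl]-5-hydroxy-3,4-(isopropylidenedioxy)cyclohexan-1-one (trans-fused acetonide; 5-OH cis to O-4) | CCCCCCCC/C=C\CCCCCCC[C@]1(O)CC(=O)C[C@@H]2OC(C)(C)O[C@@H]12 | intermediate
12 | (4R,5S)-5-[(8Z)-heptadec-8-en-1-yl]-5-hydroxy-4-[(2-hydroxypropan-2-yl)oxy]cyclohex-2-en-1-one | CCCCCCCC/C=C\CCCCCCC[C@]1(O)CC(=O)C=C[C@H]1OC(C)(C)O | intermediate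
13 | (4R,5S)-5-[(8Z)-heptadec-8-en-1-yl]-4,5-dihydroxycyclohex-2-en-1-one (cis-diol) | CCCCCCCC/C=C\CCCCCCC[C@]1(O)CC(=O)C=C[C@H]1O | target

**Step count and risks**

Total step count: 5. Longest linear sequence: 4 (steps 1, 3, 4, 5); step 2 is a one-step side branch.

**Step 5 (most likely to fail).** Three things can go wrong:
- The C5 selectivity rests on an equatorial-chain preference of roughly 1 kcal/mol plus the Felkin–Anh alignment.
- In ketol 11 the C3–O bond is locked equatorial by the trans-fused acetonide, so it is poorly aligned with the C1–C2 enolate. DBU may open it slowly, or may instead expel the axial tertiary 5-OH, which leads on to the 2-alkylhydroquinone.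
- Acyclic β-elimination of 10 could precede ring closure.

Fallback: set out from 11, isolated after the proline stage. Hydrolyse the strained trans-acetonide with 80% aqueous acetic acid at rt to the triol (3S,4R,5S)-5-[(8Z)-heptadec-8-en-1-yl]-3,4,5-trihydroxycyclohexan-1-one F1. Then acylate the only unhindered secondary hydroxyl (Ac2O 1.1 equiv, Et3N, cat. DMAP, CH2Cl2, −20 °C) to (3S,4R,5S)-3-acetoxy-5-[(8Z)-heptadec-8-en-1-yl]-4,5-dihydroxycyclohexan-1-one F2. F2 loses acetic acid by E1cB with the triethylamine already present, since a β-acetoxy group needs no special alignment, and the route is rejoined at 13.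

**Step 3.** The primary-amine syn-aldol is best documented for hydroxyacetone in excess with aromatic or α-branched aldehydes. Here the long-chain ketone is limiting and the acceptor is α-unbranched, so conversion may be low, 7 may self-condense, and the ee may fall.

Fallback: set out from 5 and 7 and abandon the syn series for the secondary-amine (E)-enamine manifold. D-proline (30 mol%, DMSO/CHCl3, rt) gives the anti-diol (2R,3R,12Z)-2,3-dihydroxy-1-(2-methyl-1,3-dioxolan-2-yl)henicos-12-en-4-one F3 with the same C4 configuration; proline with hydroxyacetone is documented to give high ee with α-unbranched aliphatic aldehydes. The step 4 conditions then give, through (9Z)-1-[(4R,5R)-2,2-dimethyl-5-[(2-methyl-1,3-dioxolan-2-yl)methyl]-1,3-dioxolan-4-yl]octadec-9-en-1-one F4, the cis-acetonide (9Z)-1-[(4R,5R)-2,2-dimethyl-5-(2-oxopropyl)-1,3-dioxolan-4-yl]octadec-9-en-1-one F5. Proline ring closure gives the cis-fused ketol (3R,4R,5S)-5-[(8Z)-heptadec-8-en-1-yl]-5-hydroxy-3,4-(isopropylidenedioxy)cyclohexan-1-one F6, in which C3–O can sit axial, so DBU opens it as in the quinic-acid series. The route is rejoined at hemiketal 12 and hence 13. The price is a less secure C5 selectivity in the cis-fused transition state.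

**Step 2.** The partial reduction may over-reduce, and the small β-ketal aldehyde is volatile and water-soluble.

Fallback: set out from 6, reduce fully with LiAlH4 (Et2O, 0 °C) to 2-(2-methyl-1,3-dioxolan-2-yl)ethan-1-ol F7, and re-oxidise under Swern conditions (or TEMPO/PhI(OAc)2) to rejoin at 7.

**Further compounds**
F1 | step 5 | (3S,4R,5S)-5-[(8Z)-heptadec-8-en-1-yl]-3,4,5-trihydroxycyclohexan-1-one | CCCCCCCC/C=C\CCCCCCC[C@]1(O)CC(=O)C[C@H](O)[C@H]1O
F2 | step 5 | (3S,4R,5S)-3-acetoxy-5-[(8Z)-heptadec-8-en-1-yl]-4,5-dihydroxycyclohexan-1-one | CCCCCCCC/C=C\CCCCCCC[C@]1(O)CC(=O)C[C@H](OC(C)=O)[C@H]1O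
F3 | step 3 | (2R,3R,12Z)-2,3-dihydroxy-1-(2-methyl-1,3-dioxolan-2-yl)henicos-12-en-4-one | CCCCCCCC/C=C\CCCCCCCC(=O)[C@H](O)[C@H](O)CC1(C)OCCO1
F4 | step 3 | (9Z)-1-[(4R,5R)-2,2-dimethyl-5-[(2-methyl-1,3-dioxolan-2-yl)methyl]-1,3-dioxolan-4-yl]octadec-9-en-1-one | CCCCCCCC/C=C\CCCCCCCC(=O)[C@@H]1OC(C)(C)O[C@@H]1CC2(C)OCCO2
F5 | step 3 | (9Z)-1-[(4R,5R)-2,2-dimethyl-5-(2-oxopropyl)-1,3-dioxolan-4-yl]octadec-9-en-1-one | CCCCCCCC/C=C\CCCCCCCC(=O)[C@@H]1OC(C)(C)O[C@@H]1CC(C)=O
F6 | step 3 | (3R,4R,5S)-5-[(8Z)-heptadec-8-en-1-yl]-5-hydroxy-3,4-(isopropylidenedioxy)cyclohexan-1-one (cis-fused acetonide) | CCCCCCCC/C=C\CCCCCCC[C@]1(O)CC(=O)C[C@H]2OC(C)(C)O[C@@H]12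
F7 | step 2 | 2-(2-methyl-1,3-dioxolan-2-yl)ethan-1-ol | CC1(CCO)OCCO1
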